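## Structural features

The target is a flavanone. Ring A (a benzene ring) is fused through C4a–C8a to ring C (a 2,3-dihydropyran-4-one, O1–C2–C3–C4), and ring B, a 3-hydroxy-4-methoxyphenyl group, sits on C2. Ring A is pentasubstituted in a phloroglucinol pattern: the C4 carbonyl on C4a, methoxy groups on C5 and C7, a prenyl group on C8, O1 on C8a, and a single hydrogen on C6. C2 is the only stereocentre, (S), with no stereocentre next to it. It is benzylic to an electron-rich ring, carries O1 and lies β to the ketone, so base can open ring C to the achiral chalcone and strong acid can ionise C2–O1; either path racemises it. The prenyl alkene does not tolerate strong acid, halogen or hydrogenation, and the 3'-phenol must be masked wherever a Lewis acid, a silyl ketene acetal or a methylating agent is used. The real difficulty is regiochemical: C6 and C8 both lie between two oxygen-bearing carbons and behave alike towards electrophiles, so prenylation or acylation of a preformed ring A does not tell them apart. The key step exploits the C4a=C8a enol ether double bond of a chiral ring C precursor, which already holds O1 on C8a and the carbonyl on C4. Ring A is grown across this bond from a four-carbon diene whose prenyl-bearing end bonds to C8a, so the prenyl group can only end on C8.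

## Logic of the disconnections

**17 ⇒ 16.** A methoxymethyl group is placed on the ring B oxygen (O–CH2 bond). The free phenol would quench the silyl diene, bind the titanium catalyst and be methylated together with O5, so it is masked from the first step. Nothing is gained in skeleton, only in chemoselectivity. The forward step must cleave an aryl acetal with acid weak enough to spare the prenyl alkene and C2–O1.

**16 ⇒ 15.** The O5–CH3 bond is cut. O5 comes from the ketene acetal end of the diene and emerges from the annulation as a silylated hydroxyl, so the methyl group is added afterwards. The forward step must methylate a phenol hydrogen-bonded to the C4 carbonyl without a base able to open ring C.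

**15 ⇒ 6 + 12.** The C4a–C5 and C8–C8a bonds are cut, removing ring A entirely. This answers the regiochemical problem: O1 is already on the carbon that becomes C8a, and the prenyl group rides on the diene terminus that bonds to it. A tricyclic arene falls into a monocyclic bromo enone and an acyclic diene of similar size. The forward step demands a match of diene and dienophile polarity, enough reactivity from a deactivated enone, aromatisation by loss of HBr and methanol and not of O1, and conditions that leave C2 alone.

**6 ⇒ 5.** The C5–Br bond is cut (pyranone numbering). The bromine activates the enone, marks the carbon that takes the ketene acetal end and supplies the leaving group for aromatisation. The forward step must halogenate the enol ether carbon in preference to ring B and without free acid.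

**5 ⇒ 2 + 3.** The O1–C6 and C2–C3 bonds are cut (pyranone numbering), a hetero-Diels–Alder disconnection. Ring C and the only stereocentre come from an aldehyde in one step. The forward step demands catalyst control of the aldehyde face.

**2 ⇒ 1.** The O–CH2 bond of the acetal is cut, leading to a commercial phenolic aldehyde. The forward step is a simple O-alkylation.

**12 ⇒ 11.** The O–Si bond is cut. The forward step demands deprotonation at the γ-carbon and not at C2, and a C3=C4 geometry that leaves the prenyl chain on the outer side of the diene.

**11 ⇒ 9.** The enol O–CH3 bond is cut, leading to a β-keto ester. The forward step needs an acid catalyst mild enough for the trisubstituted alkene.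

**9 ⇒ 7 + 8.** The C4–C5 bond of the keto ester is cut, giving two commercial materials. The forward step demands alkylation at the terminal carbon, which the dianion provides, and substitution at the primary carbon of the allylic bromide.

## Other disconnections considered

**Alternative 1:** The cut is O1–C8a. In the forward sense the open-chain diol A1, whose ring A carries bromine on the future C8a, would close to the flavan-4-ol A2 by copper-catalysed intramolecular aryl etherification (CuI, a phenanthroline-type ligand, Cs2CO3, toluene, about 110 °C). Oxidation of the C4 hydroxyl of A2 would then give 16.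
- In its favour: the C2–O bond is never broken, so C2 is retained by construction. No ketone is present during ring closure, so ring C cannot open by elimination. O5 is methylated from the start. The reaction class is established.
- Against it: ring A of A1 must be made as a fully substituted aryl bromide with the bromine between the prenyl group and the side chain. The C6/C8 problem is therefore only moved into an arene synthesis, and the coupling site is hindered and electron-rich. Two carbinol centres must be set although one is oxidised away.
- Comparison: on protection of C2 it is the equal of the chosen plan. On precedent of the key step and on the end game (no methylation of a hydrogen-bonded phenol) it is the better. On regiocontrol of ring A and on step count (about eleven or twelve against nine) it is the weaker.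

**Alternative 2:** The cut is C4–C4a. The (S)-aryl ether A3, a Weinreb amide with bromine on the future C4a, would undergo bromine–lithium exchange (n-BuLi or t-BuLi, THF, −78 °C or below), and the aryllithium would acylate itself on the amide (Parham closure) to give A4, which is identical with 16.
- In its favour: the ketone arrives at the right oxidation level and over-addition is blocked by the chelated tetrahedral intermediate. Only the acetal cleavage would remain. This type of closure to chroman-4-ones is precedented.
- Against it: A3 needs a stereospecific C2–O bond between a phenol substituted at both ortho positions and an electron-rich benzylic alcohol, where inversion can leak through ionisation. In A3 the protons α to the amide and the benzylic C2–H are exposed to organolithium; deprotonation α to the amide would expel the phenoxide and destroy C2. The regiochemistry of ring A again rests on a separate arene synthesis.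
- Comparison: in end game and in precedent it is the better of the two. In how C2 is threatened it is the weaker (strong base against weak base). In step count it is about equal or slightly longer. In regiocontrol it is the weaker.

**Alternative 3:** The cut is C5–C6. The pyranone A5 carries an ester on the future C4a and a prenylated methyl ketone side chain on the future C8a. Its dianion (LDA or LiHMDS, THF, −78 °C and warming) would attack the ester through the terminal methyl carbon and tautomerise to the 5,7-dihydroxyflavanone A6.
- In its favour: like the chosen plan it grows ring A on a chiral ring C, so O1 and the prenyl group are placed by construction. Aromatisation needs no leaving group, so loss of HBr against loss of O1 never arises. The closure is intramolecular and does not depend on a deactivated dienophile.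
- Against it: A5 is densely functionalised and no short path to it from a chiral pyranone is apparent. Excess strong base can deprotonate C3 and open ring C. A6 has two free phenols, so the 7-hydroxyl must be methylated selectively before the 5-hydroxyl, lengthening the end game.
- Comparison: on regiocontrol it is the equal of the chosen plan. On the ease of the ring-forming event itself it is the better. On access to the precursor, on basicity towards C2 and on step count it is the weaker.

Key step: step 7

Remark 1: C2 has the same spatial arrangement and the same ranking of substituents (O1 > aryl > C3 > H) in 4, 5, 6 and 13 to 17, so it is (S) throughout. Flavanone numbering is used for 13 to 17 and pyranone numbering for 5 and 6.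

Remark 2: only the C3=C4 geometry of 12 matters; (3Z) places the prenyl chain on the outer side of the s-cis diene, and the C1=C2 geometry disappears on aromatisation.

## Route

Step 1
Reactants: 1 isovanillin (3-hydroxy-4-methoxybenzaldehyde)
Product: 2 4-methoxy-3-(methoxymethoxy)benzaldehyde
Conditions: MOMCl, K2CO3, DMF, 0 °C to rt
Reagents that add atoms: chloromethyl methyl ether, COCCl
Why: O-alkylation of the phenoxide with a reactive α-chloro ether (Williamson type); the aldehyde is inert to these conditions.

Step 2
Reactants: 2 4-methoxy-3-(methoxymethoxy)benzaldehyde; 3 Danishefsky's diene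
Product: 5 (2S)-2-[4-methoxy-3-(methoxymethoxy)phenyl]-2,3-dihydro-4H-pyran-4-one, via silylated aldol adduct 4 (not isolated)
Conditions: (S)-BINOL/Ti(OiPr)4 (10 mol%), 4 Å MS, Et2O, −20 °C; then TFA (0.2 equiv), CH2Cl2, 0 °C
Reagents that add atoms: none
Why: Formal hetero-Diels–Alder reaction: titanium–BINOL-catalysed Mukaiyama aldol addition of the enol silane end of 3 to the aldehyde, then acid-induced closure of 4 with loss of methanol. C2 is set by the chiral Lewis acid; attack on the Si face gives (S), and (S)-BINOL is chosen on the expectation that it directs to this face as in the related allylation and aldol reactions of this catalyst family, the sense to be confirmed on 5 and the antipodal ligand used if needed. A catalytic amount of TFA at 0 °C should leave the aryl acetal intact.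

Step 3
Reactants: 5 (2S)-2-[4-methoxy-3-(methoxymethoxy)phenyl]-2,3-dihydro-4H-pyran-4-one
Product: 6 (2S)-5-bromo-2-[4-methoxy-3-(methoxymethoxy)phenyl]-2,3-dihydro-4H-pyran-4-one
Conditions: NBS (1.05 equiv), CH2Cl2, 0 °C, dark
Reagents that add atoms: N-bromosuccinimide, O=C1CCC(=O)N1Br
Why: Electrophilic α-halogenation of a vinylogous ester: bromine is delivered to the nucleophilic C5 and the oxocarbenium ion at C6 loses H-5 to the succinimide anion. The enol ether carbon should be far more nucleophilic than ring B, and no free acid builds up, so C2 is not put at risk.

Step 4
Reactants: 7 methyl acetoacetate; 8 prenyl bromide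
Product: 9 methyl 7-methyl-3-oxooct-6-enoate
Conditions: NaH, THF, 0 °C; n-BuLi, 0 °C; 8, 0 °C to rt; aq. HCl work-up
Reagents that add atoms: none
Why: Alkylation of the acetoacetate dianion takes place at the more basic terminal carbon, and the primary allylic bromide reacts by direct substitution at its CH2.

Step 5
Reactants: 9 methyl 7-methyl-3-oxooct-6-enoate
Product: 11 methyl (2E)-3-methoxy-7-methylocta-2,6-dienoate, via dimethyl ketal 10 (not isolated)
Conditions: HC(OMe)3, H2SO4 (cat.), MeOH, rt; then distillation under reduced pressure
Reagents that add atoms: trimethyl orthoformate, COC(OC)OC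
Why: Acid-catalysed ketalisation with the orthoester, then loss of methanol towards the conjugated (E)-β-methoxy enoate. A trace of acid in an anhydrous medium at rt should not touch the trisubstituted alkene.

Step 6
Reactants: 11 methyl (2E)-3-methoxy-7-methylocta-2,6-dienoate
Product: 12 (1Z,3Z)-1,3-dimethoxy-7-methyl-1-(trimethylsilyloxy)octa-1,3,6-triene
Conditions: LDA, THF, −78 °C; TMSCl, −78 °C to rt; non-aqueous work-up
Reagents that add atoms: chlorotrimethylsilane, C[Si](C)(C)Cl
Why: Kinetic γ-deprotonation of the vinylogous carbonate and O-silylation of the dienolate, the standard entry to 1-alkoxy-1-silyloxy dienes. The (3Z) isomer is expected because the chain on C4 prefers to lie away from C2.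

Step 7
Reactants: 6 (2S)-5-bromo-2-[4-methoxy-3-(methoxymethoxy)phenyl]-2,3-dihydro-4H-pyran-4-one; 12 (1Z,3Z)-1,3-dimethoxy-7-methyl-1-(trimethylsilyloxy)octa-1,3,6-triene
Product: 15 (2S)-5-hydroxy-7,4'-dimethoxy-3'-(methoxymethoxy)-8-prenylflavanone, via bromo ketal cycloadduct 13 (not isolated), via aryl trimethylsilyl ether 14 (not isolated)
Conditions: 12 (3 equiv), 2,6-lutidine (2 equiv), PhMe (1 M), 100 °C, sealed tube; then 10% aq. citric acid, THF, rt
Reagents that add atoms: none
Why: Proposed new method: C4 of 12, the prenyl-bearing end, is the nucleophilic terminus of the silyl ketene acetal diene, and C6 of 6 (C8a in flavanone numbering) is the electrophilic β-carbon of the bromo enone, so bonding should begin between these two carbons and be completed by closure of the ketene acetal carbon onto the bromine-bearing C5 of 6 (C4a), either in one asynchronous [4+2] event or by Michael addition and collapse of the resulting ion pair. The closest known reaction type is the regiocontrolled cycloaddition and aromatisation of 1-alkoxy-1-silyloxy dienes with bromoquinones and with chromones that carry an acceptor on C3; a 5-bromo-2,3-dihydropyran-4-one has not served as the two-carbon partner, and the α-bromine is relied on to lower the LUMO of this vinylogous ester. Ring A is closed by this intermolecular [4+2] annulation across the C4a=C8a bond of ring C, which should give the cis-fused bromo ketal 13. In 13 the mixed ketal at C5 can ionise with help from the C7 methoxy group and lose methanol together with H-8, and the cyclohexadiene so formed then loses HBr across C4a–C8a under the pull of aromatisation to give 14, whose silyl ether the citric acid work-up hydrolyses to the hydrogen-bonded phenol 15. No stereocentre of 15 is made here: the four sp3 centres created in 13 are all flattened, and C2, outside the reacting system, meets only a weak hindered pyridine base and a weak acid. The step needs regioselectivity (prenyl on C8 and not on C6), secured by the matched polarity of the two partners and reinforced by the bromine sitting on the carbon that takes the ketene acetal end, and it needs aromatisation by loss of HBr and not of O1, secured because C4a of 13 bears bromine and no hydrogen, so no enolate can form there to push O1 out. 2,6-Lutidine binds the HBr, which keeps the methoxymethyl ether and the prenyl alkene away from strong acid, and any 5-O-methyl product formed by loss of silanol in place of methanol is 16, the next compound of the route.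

Step 8
Reactants: 15 (2S)-5-hydroxy-7,4'-dimethoxy-3'-(methoxymethoxy)-8-prenylflavanone
Product: 16 (2S)-5,7,4'-trimethoxy-3'-(methoxymethoxy)-8-prenylflavanone
Conditions: MeI (excess), Ag2O, DMF, rt, dark
Reagents that add atoms: iodomethane, CI
Why: Silver-oxide-mediated O-methylation of the hydrogen-bonded phenol. Ag2O is a weak base that should not enolise the C4 ketone to a useful extent, so ring C should stay closed and C2 keep its configuration.

Step 9
Reactants: 16 (2S)-5,7,4'-trimethoxy-3'-(methoxymethoxy)-8-prenylflavanone
Product: 17 (2S)-3'-hydroxy-5,7,4'-trimethoxy-8-prenylflavanone (the target)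
Conditions: HCl (1 M), MeOH, 40 °C
Reagents that add atoms: none
Why: Acid-catalysed acetal exchange with methanol frees the phenol. Dilute acid at this temperature should neither add across the prenyl alkene (no free hydroxyl sits ortho to it) nor ionise C2–O1.

## Compound list

1 | isovanillin (3-hydroxy-4-methoxybenzaldehyde) | COc1ccc(C=O)cc1O | starting material
2 | 4-methoxy-3-(methoxymethoxy)benzaldehyde | COCOc1cc(C=O)ccc1OC | intermediate
3 | Danishefsky's diene, (E)-1-methoxy-3-(trimethylsilyloxy)buta-1,3-diene | CO/C=C/C(=C)O[Si](C)(C)C | starting material
4 | (1E,5S)-1-methoxy-5-[4-methoxy-3-(methoxymethoxy)phenyl]-5-(trimethylsilyloxy)pent-1-en-3-one | CO/C=C/C(=O)C[C@H](O[Si](C)(C)C)c1ccc(OC)c(OCOC)c1 | intermediate (not isolated)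
5 | (2S)-2-[4-methoxy-3-(methoxymethoxy)phenyl]-2,3-dihydro-4H-pyran-4-one | COc1ccc([C@@H]2CC(=O)C=CO2)cc1OCOC | intermediate
6 | (2S)-5-bromo-2-[4-methoxy-3-(methoxymethoxy)phenyl]-2,3-dihydro-4H-pyran-4-one | COc1ccc([C@@H]2CC(=O)C(Br)=CO2)cc1OCOC | intermediate
7 | methyl acetoacetate | COC(=O)CC(C)=O | starting material
8 | prenyl bromide (1-bromo-3-methylbut-2-ene) | CC(C)=CCBr | starting material
9 | methyl 7-methyl-3-oxooct-6-enoate | COC(=O)CC(=O)CCC=C(C)C | intermediate
10 | methyl 3,3-dimethoxy-7-methyloct-6-enoate | COC(=O)CC(OC)(OC)CCC=C(C)C | intermediate (not isolated)
11 | methyl (2E)-3-methoxy-7-methylocta-2,6-dienoate | COC(=O)/C=C(/OC)CCC=C(C)C | intermediate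
12 | (1Z,3Z)-1,3-dimethoxy-7-methyl-1-(trimethylsilyloxy)octa-1,3,6-triene | CO/C(O[Si](C)(C)C)=C/C(OC)=C/CC=C(C)C | intermediate
13 | (2S)-4a-bromo-5,7-dimethoxy-2-[4-methoxy-3-(methoxymethoxy)phenyl]-8-(3-methylbut-2-enyl)-5-(trimethylsilyloxy)-2,3,4a,5,8,8a-hexahydrochromen-4-one (cis ring fusion expected; the four transient centres are not defined) | COc1ccc([C@@H]2CC(=O)C3(Br)C(OC)(O[Si](C)(C)C)C=C(OC)C(CC=C(C)C)C3O2)cc1OCOC | intermediate (not isolated)
14 | (2S)-7,4'-dimethoxy-3'-(methoxymethoxy)-8-prenyl-5-(trimethylsilyloxy)flavanone | COc1ccc([C@@H]2CC(=O)c3c(O[Si](C)(C)C)cc(OC)c(CC=C(C)C)c3O2)cc1OCOC | intermediate (not isolated)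
15 | (2S)-5-hydroxy-7,4'-dimethoxy-3'-(methoxymethoxy)-8-prenylflavanone | COc1ccc([C@@H]2CC(=O)c3c(O)cc(OC)c(CC=C(C)C)c3O2)cc1OCOC | intermediate
16 | (2S)-5,7,4'-trimethoxy-3'-(methoxymethoxy)-8-prenylflavanone | COc1ccc([C@@H]2CC(=O)c3c(OC)cc(OC)c(CC=C(C)C)c3O2)cc1OCOC | intermediate
17 | (2S)-3'-hydroxy-5,7,4'-trimethoxy-8-prenylflavanone | COc1ccc([C@@H]2CC(=O)c3c(OC)cc(OC)c(CC=C(C)C)c3O2)cc1O | target

## Step count and least certain steps

Total steps: 9. Longest linear sequence: 6 steps (1, 2, 3, 7, 8, 9; the diene branch 4, 5, 6, 7, 8, 9 is equally long).

**Step 7 (key step).**
- What may go wrong: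
  - The cycloaddition may be too slow. The enone of 6 is deactivated by O1, and 12 can decay on prolonged heating by silyl migration or hydrolysis back to 11.
  - A share of 12 with the other C3=C4 geometry would react even more slowly.
  - Aromatisation may stall at the ketal stage or be diverted by reductive loss of bromine, after which ring C could open.
  - Acid set free faster than it is bound could strip the acetal.
- A change of conditions only (about 12 kbar in CH2Cl2 at 40 °C) would be tried first.
- Fallback: it leaves the cycloaddition, uses known reactions, sets out from 2 and returns at 15. Claisen–Schmidt condensation of 2 with purchased 2',6'-dihydroxy-4'-methoxyacetophenone F1 (KOH, EtOH–H2O, rt) should give the 2',6'-dihydroxychalcone F2. Because ring A of F2 is symmetric, closure with NaOAc in refluxing EtOH can give only one flavanone, the racemic 5-hydroxy-7-methoxyflavanone F3. Mitsunobu etherification of the 5-hydroxyl with 3-methylbut-2-en-1-ol (PPh3, DIAD, THF) should give the racemic 5-O-prenyl ether F4. Claisen–Cope rearrangement catalysed by Eu(fod)3 (CHCl3, 60 °C) should then carry the prenyl group to the position para to O5, which is C8, giving the racemic 8-prenylflavanone F5; this para preference is the known entry to 8-prenylflavanones. Preparative chromatography on a chiral stationary phase then separates 15 from its (2R) antipode F6. The cost is half of the material and a regiochemical outcome that rests on the rearrangement and no longer on construction.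

**Step 8.**
- What may go wrong: the hydrogen-bonded 5-hydroxyl reacts slowly, and under prolonged exposure to a basic oxide ring C may open to the chalcone, with racemisation and O-methylation of the opened phenol.
- Fallback: it sets out from 15 and returns at 16, replacing phenoxide alkylation by Mitsunobu etherification with methanol (MeOH, PPh3, DIAD, THF, rt). The phenol then reacts as the acid partner of an alkoxyphosphonium salt and no metal base is present; no compound outside the list is made (F0).

**Step 3.**
- What may go wrong: bromination may compete on the electron-rich ring B or go on to a second bromine, and HBr formed in such side reactions could ionise the benzylic C2–O1 bond.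
- Fallback: it sets out from 5 and returns at 6, changing substitution into addition and elimination. Br2 (1.0 equiv, CH2Cl2, −78 °C) adds across the enol ether double bond faster than it attacks an arene at that temperature, giving the trans-5,6-dibromide F7. Et3N (−78 to 0 °C) then removes HBr through the acidic H-5.

**Step 2.**
- What may go wrong: facial selectivity may be poorer with this electron-rich aldehyde, the face may be the opposite of the one expected for the chosen ligand, or part of the acetal may be lost in the acid treatment.
- Fallback: it sets out from 2 and 3 and returns at 5, giving up asymmetric induction. ZnCl2 (THF, rt) should give the racemic cycloadduct F8 (not isolated), and TFA converts it into the racemic pyranone F9. Preparative chromatography on a chiral stationary phase separates 5 from its (R) antipode F10.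

## Further compounds

F1 | step 7 | 2',6'-dihydroxy-4'-methoxyacetophenone (purchased) | CC(=O)c1c(O)cc(OC)cc1O
F2 | step 7 | (E)-1-(2,6-dihydroxy-4-methoxyphenyl)-3-[4-methoxy-3-(methoxymethoxy)phenyl]prop-2-en-1-one | COCOc1cc(/C=C/C(=O)c2c(O)cc(OC)cc2O)ccc1OC
F3 | step 7 | racemic 5-hydroxy-7,4'-dimethoxy-3'-(methoxymethoxy)flavanone | COc1ccc(C2CC(=O)c3c(O)cc(OC)cc3O2)cc1OCOC
F4 | step 7 | racemic 7,4'-dimethoxy-3'-(methoxymethoxy)-5-(3-methylbut-2-enyloxy)flavanone | COc1ccc(C2CC(=O)c3c(OCC=C(C)C)cc(OC)cc3O2)cc1OCOC
F5 | step 7 | racemic 5-hydroxy-7,4'-dimethoxy-3'-(methoxymethoxy)-8-prenylflavanone | COc1ccc(C2CC(=O)c3c(O)cc(OC)c(CC=C(C)C)c3O2)cc1OCOC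
F6 | step 7 | (2R)-5-hydroxy-7,4'-dimethoxy-3'-(methoxymethoxy)-8-prenylflavanone | COc1ccc([C@H]2CC(=O)c3c(O)cc(OC)c(CC=C(C)C)c3O2)cc1OCOC
F0 | step 8 | none | none
F7 | step 3 | (2S)-5,6-dibromo-2-[4-methoxy-3-(methoxymethoxy)phenyl]tetrahydropyran-4-one (5,6-trans expected) | COc1ccc([C@@H]2CC(=O)C(Br)C(Br)O2)cc1OCOC
F8 | step 2 | racemic 6-methoxy-2-[4-methoxy-3-(methoxymethoxy)phenyl]-4-(trimethylsilyloxy)-3,6-dihydro-2H-pyran | COC1C=C(O[Si](C)(C)C)CC(c2ccc(OC)c(OCOC)c2)O1
F9 | step 2 | racemic 2-[4-methoxy-3-(methoxymethoxy)phenyl]-2,3-dihydro-4H-pyran-4-one | COc1ccc(C2CC(=O)C=CO2)cc1OCOC
F10 | step 2 | (2R)-2-[4-methoxy-3-(methoxymethoxy)phenyl]-2,3-dihydro-4H-pyran-4-one | COc1ccc([C@H]2CC(=O)C=CO2)cc1OCOC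
A1 | alternative 1 | (1S,3S)-1-[2-bromo-4,6-dimethoxy-3-(3-methylbut-2-enyl)phenyl]-3-[4-methoxy-3-(methoxymethoxy)phenyl]propane-1,3-diol | COc1ccc([C@@H](O)C[C@H](O)c2c(OC)cc(OC)c(CC=C(C)C)c2Br)cc1OCOC
A2 | alternative 1 | (2S,4S)-5,7,4'-trimethoxy-3'-(methoxymethoxy)-8-prenylflavan-4-ol | COc1ccc([C@@H]2C[C@H](O)c3c(OC)cc(OC)c(CC=C(C)C)c3O2)cc1OCOC
A3 | alternative 2 | (3S)-3-[2-bromo-3,5-dimethoxy-6-(3-methylbut-2-enyl)phenoxy]-N-methoxy-3-[4-methoxy-3-(methoxymethoxy)phenyl]-N-methylpropanamide | COc1ccc([C@H](CC(=O)N(C)OC)Oc2c(Br)c(OC)cc(OC)c2CC=C(C)C)cc1OCOC
A4 | alternative 2 | (2S)-5,7,4'-trimethoxy-3'-(methoxymethoxy)-8-prenylflavanone (identical with 16) | COc1ccc([C@@H]2CC(=O)c3c(OC)cc(OC)c(CC=C(C)C)c3O2)cc1OCOC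
A5 | alternative 3 | methyl (2S)-2-[4-methoxy-3-(methoxymethoxy)phenyl]-6-(6-methyl-2-oxohept-5-en-3-yl)-4-oxo-3,4-dihydro-2H-pyran-5-carboxylate | COc1ccc([C@@H]2CC(=O)C(C(=O)OC)=C(C(CC=C(C)C)C(C)=O)O2)cc1OCOC
A6 | alternative 3 | (2S)-5,7-dihydroxy-4'-methoxy-3'-(methoxymethoxy)-8-prenylflavanone | COc1ccc([C@@H]2CC(=O)c3c(O)cc(O)c(CC=C(C)C)c3O2)cc1OCOC
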